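The plan treats the C5 tertiary carbinol and the adjacent C4 exocyclic methylene of ring A as an α-ketol (C5–OH, C4=O). Its skeletal isomer, a cis-fused hydroazulene carrying the carbinol at C4 and the ketone at C5, differs only in whether C10 is bonded to C4 or to C5. One base-induced 1,2-shift of C10 from C4 to C5 therefore makes the C5–C10 bond, enlarges the cyclopentane to ring A, contracts the cycloheptene to ring B and sets C5 with its hydroxyl trans to the C10 methyl. The precursor already holds the C1 bromide, the C7=C8 alkene and a ketal-masked C7 acetyl group, and is built on a desymmetrised cyclopentanone.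

Key step: step 11

Remarks
- Numbering: ring A is C1(HBr)–C2–C3–C4–C5–C10(CH3), ring B is C5–C6–C7–C8–C9–C10, and the side chain is C7–C11(CH3)=C12–C13=C14–C15(CH3)=CH2. β is the face of the C10 methyl group and α the opposite face. The same atom numbers are kept for every intermediate, and CIP descriptors given with these locants refer to this numbering.
- Assumption: the secondary carbinol created at C5 by the allylation is formed as a mixture of epimers and is left unassigned, because it is oxidised to the ketone two steps later.
- Steps 6–7 and 16–19 prepare the two side-chain reagents and are run ahead of the steps that consume them.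

Step 1
Reactants: 1 2-methylcyclopentane-1,3-dione; 2 allyl acetate
Product: 3 2-methyl-2-(prop-2-en-1-yl)cyclopentane-1,3-dione
Conditions: Pd(PPh3)4 (2 mol %), Et3N, THF, 50 °C
Reagents that add atoms: none
Why: Tsuji–Trost allylation, in which the acidic cyclic 1,3-dione attacks the π-allyl complex generated from 2 and zerovalent palladium and ends as the C-allylated product because O-allylation is reversible under the catalyst, which installs the quaternary C10 with its methyl group and the C8–C9 allyl arm; 3 has a mirror plane, so no stereocentre arises.

Step 2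
Reactants: 3 2-methyl-2-(prop-2-en-1-yl)cyclopentane-1,3-dione
Product: 4 (2S,3S)-3-hydroxy-2-methyl-2-(prop-2-en-1-yl)cyclopentan-1-one
Conditions: baker's yeast (Saccharomyces cerevisiae), sucrose, H2O, 30 °C
Reagents that add atoms: none
Why: Enzymatic desymmetrising reduction of a prochiral 2,2-disubstituted cyclopentane-1,3-dione by the ketoreductases of baker's yeast, which should deliver hydride to one of the two enantiotopic carbonyl groups from the face of the methyl group and thereby fix both the quaternary C10 and the C1 carbinol with its hydroxyl cis to the allyl arm, the sense of induction established for this class of diones.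

Step 3
Reactants: 4 (2S,3S)-3-hydroxy-2-methyl-2-(prop-2-en-1-yl)cyclopentan-1-one
Product: 6 (2R,3R)-3-bromo-2-methyl-2-(prop-2-en-1-yl)cyclopentan-1-one, via cyclopentyl triflate 5 (not isolated)
Conditions: Tf2O, 2,6-lutidine, CH2Cl2, −78 °C; then n-Bu4NBr, −78 → 23 °C
Reagents that add atoms: tetrabutylammonium bromide, CCCC[N+](CCCC)(CCCC)CCCC.[Br-]
Why: Sulfonate displacement with Walden inversion (SN2), in which the triflate of the cyclopentanol, whose ionisation and Wagner–Meerwein shift are discouraged by the neighbouring carbonyl group, should be attacked by bromide from the opposite face so that C1–Br ends cis to the C10 methyl group as in the target.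

Step 4
Reactants: 6 (2R,3R)-3-bromo-2-methyl-2-(prop-2-en-1-yl)cyclopentan-1-one; 7 1,3-dithiane
Product: 9 3-bromo-1-(1,3-dithian-2-yl)-2-methyl-2-(prop-2-en-1-yl)cyclopentan-1-ol (OH/CH3/Br cis), via 2-lithio-1,3-dithiane 8 (not isolated)
Conditions: n-BuLi, THF, −30 °C; then 6, −78 °C; aq. NH4Cl
Reagents that add atoms: none
Why: Corey–Seebach addition of the lithiated dithiane as a formyl anion equivalent, run at −78 °C where attack on the carbonyl should outrun enolisation and substitution at the hindered bromide, with the bulky carbanion expected to approach C4 anti to the C1 bromide, that is from the face of the allyl arm, which sets the C4 hydroxyl cis to bromide and methyl and the new C4–C5 bond cis to the allyl arm.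

Step 5
Reactants: 9 3-bromo-1-(1,3-dithian-2-yl)-2-methyl-2-(prop-2-en-1-yl)cyclopentan-1-ol
Product: 10 3-bromo-1-hydroxy-2-methyl-2-(prop-2-en-1-yl)cyclopentane-1-carbaldehyde (OH/CH3/Br cis)
Conditions: PhI(O2CCF3)2, NaHCO3, MeCN/H2O (9:1), 0 °C
Reagents that add atoms: water, O
Why: Oxidative hydrolysis of the dithioacetal with a hypervalent iodine reagent, which activates sulfur within minutes at 0 °C under bicarbonate buffer and should free the aldehyde without touching the bromide or the alkene, so that the α-hydroxy aldehyde, which is prone to ring-enlarging acyloin shift on standing, can be taken crude into step 8; no stereocentre is affected.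

Step 6
Reactants: 11 3-methylbut-3-en-2-one
Product: 12 2-methyl-2-(prop-1-en-2-yl)-1,3-dioxolane
Conditions: (TMSOCH2)2, TMSOTf (1 mol %), CH2Cl2, −78 °C
Reagents that add atoms: 1,2-bis(trimethylsilyloxy)ethane, C[Si](C)(C)OCCO[Si](C)(C)C
Why: Noyori ketalisation (silyl-transfer ketal formation under catalytic TMSOTf), whose aprotic low-temperature conditions should convert the enone carbonyl into the dioxolane without conjugate addition of the glycol or migration of the double bond.

Step 7
Reactants: 12 2-methyl-2-(prop-1-en-2-yl)-1,3-dioxolane
Product: 13 2-(3-chloroprop-1-en-2-yl)-2-methyl-1,3-dioxolane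
Conditions: Ca(OCl)2, CO2 (solid), CH2Cl2/H2O, 0 °C
Reagents that add atoms: calcium hypochlorite, [Ca+2].[O-]Cl.[O-]Cl
Why: Ene-type allylic chlorination by hypochlorous acid generated from Ca(OCl)2 and CO2, in which electrophilic chlorine adds to the terminal CH2 of the isopropenyl group and a proton is lost from the methyl group, the only allylic position available, to give the 2-substituted allyl chloride.

Step 8
Reactants: 10 3-bromo-1-hydroxy-2-methyl-2-(prop-2-en-1-yl)cyclopentane-1-carbaldehyde; 13 2-(3-chloroprop-1-en-2-yl)-2-methyl-1,3-dioxolane
Product: 14 1-[3-bromo-1-hydroxy-2-methyl-2-(prop-2-en-1-yl)cyclopentyl]-3-(2-methyl-1,3-dioxolan-2-yl)but-3-en-1-ol (C5 epimers)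
Conditions: Zn dust, sat. aq. NH4Cl/THF (1:1), 23 °C
Reagents that add atoms: none
Why: Aqueous Barbier allylation with zinc, which should add the 2-substituted allyl unit chemoselectively to the aldehyde in the presence of the free tertiary hydroxyl, the ketal and the secondary bromide and forge C5–C6; the new C5 carbinol is formed without control, which does not matter because C5 becomes a ketone in step 10.

Step 9
Reactants: 14 the diol diene of step 8
Product: 15 cis-fused hydroazulene diol (C4 β-OH; C5 OH either way; C1 β-Br; C7=C8; dioxolane on C7)
Conditions: second-generation Grubbs catalyst (H2IMes)(PCy3)Cl2Ru=CHPh (5 mol %), 1,4-benzoquinone (10 mol %), toluene, 80 °C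
Reagents that add atoms: none
Why: Ring-closing olefin metathesis, favoured because the allyl arm on C10 and the C5–C6–C7 chain on C4 are held cis on the cyclopentane, should join C7 to C8 with loss of ethene and give the trisubstituted cycloheptene, the ruthenium carbene tolerating the free hydroxyls, the ketal and the bromide while benzoquinone suppresses hydride-induced double-bond migration.

Step 10
Reactants: 15 cis-fused hydroazulene diol
Product: 16 (1R,4S,10R) cis-fused hydroazulene α-ketol (C4 β-OH; C5 ketone; C1 β-Br; C7=C8; dioxolane on C7)
Conditions: IBX (2-iodoxybenzoic acid), DMSO, 23 °C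
Reagents that add atoms: none
Why: IBX oxidation, which should convert the secondary C5 carbinol of the vicinal diol into the ketone without cleaving the C4–C5 bond and leave the tertiary C4 hydroxyl untouched, under neutral conditions at room temperature that neither draw the β,γ double bond into conjugation nor start the ketol shift.

Step 11
Reactants: 16 (1R,4S,10R) cis-fused hydroazulene α-ketol
Product: 17 (1R,5S,10R) trans-decalin α-ketol (C5 α-OH; C4 ketone; C1 β-Br; C7=C8; dioxolane on C7)
Conditions: KOMe (0.2 equiv), MeOH, 0 → 23 °C
Reagents that add atoms: none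
Why: Potassium methoxide in methanol reversibly deprotonates the C4 hydroxyl, and as the C4–O π bond forms the C4–C10 σ bond shifts suprafacially, with retention at C10, onto the C5 carbonyl carbon, so that C4 becomes the ketone and C5 the carbinol. The closest known reaction type is the base-catalysed α-ketol (acyloin) rearrangement, as in the D-homoannulation of 17α-hydroxy-20-ketosteroids. Neither ring is closed end to end: ring A arises by one-carbon enlargement of the cyclopentane and ring B by one-carbon contraction of the cycloheptene, both through one three-centre C4–C10–C5 transition state, formally a 3-exo-trig attack of the migrating carbon on the carbonyl group. The new stereocentre C5 is controlled by the conformation about C4–C5: with the solvated potassium alkoxide the two C–O dipoles lie anti, an arrangement that in the cis-fused ring also avoids eclipsing C3 with C6, and from this rotamer C10 reaches the carbonyl face that leaves the C5 hydroxyl trans to the C10 methyl group. The step needs anti over syn delivery and migration of C10 over C3; the first is secured by the non-chelating counter-ion and the protic solvent, the second by the loss of strain of both odd-membered rings on the way to the decalin, which the bridged product of C3 migration does not offer. Once formed, 17 should persist because its C5–C6 and C5–C10 bonds lie near the plane of the C4 carbonyl group, the axial site being taken by oxygen, and because the quaternary C5 insulates the C4 ketone from the C7=C8 bond.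

Step 12
Reactants: 17 (1R,5S,10R) trans-decalin α-ketol
Product: 18 saturated trans-decalin α-ketol (C7 substituent β; H7 α)
Conditions: [Ir(cod)(PCy3)(py)]PF6 (5 mol %), H2 (1 atm), CH2Cl2, 23 °C
Reagents that add atoms: none
Why: Hydroxyl-directed hydrogenation with the Crabtree catalyst, in which the axial C5 hydroxyl on the α face binds the cationic iridium centre and both hydrogen atoms should be delivered to the α face of the homoallylic C7=C8 bond, so that C7 receives its hydrogen α and keeps the ketal-bearing substituent β and equatorial as the target requires; this control is available only after the rearrangement, since before it the sole hydroxyl lies on the β face.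

Step 13
Reactants: 18 saturated trans-decalin α-ketol
Product: 19 C4 exocyclic methylene decalinol (dioxolane still on the C7 substituent)
Conditions: Zn, CH2Br2, TiCl4, THF/CH2Cl2, 0 → 23 °C
Reagents that add atoms: dibromomethane, BrCBr
Why: Takai–Lombardo methylenation, whose non-basic gem-dimetallic reagent should convert the hindered C4 ketone of the α-ketol into the exocyclic methylene without the C3 enolisation (and cyclopropane closure onto C1), the alkoxide-driven fragmentation or the ketol shift that a phosphorus ylide could provoke.

Step 14
Reactants: 19 C4 exocyclic methylene decalinol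
Product: 20 C7 β-acetyl decalinol (methyl ketone)
Conditions: PPTS, acetone/H2O (10:1), 40 °C
Reagents that add atoms: water, O
Why: Acid-catalysed ketal hydrolysis with a weak pyridinium acid, which should release the C7 acetyl group while the tertiary allylic alcohol and the bromide survive; C7 becomes epimerisable but already carries its substituent equatorial.

Step 15
Reactants: 20 C7 β-acetyl decalinol
Product: 21 C5 trimethylsilyl ether of the methyl ketone
Conditions: N-(trimethylsilyl)imidazole, CH2Cl2, 23 °C
Reagents that add atoms: N-(trimethylsilyl)imidazole, C[Si](C)(C)n1ccnc1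
Why: Silylation of the tertiary alcohol with a neutral N-silylimidazole, which should cap the C5 hydroxyl without enolising the methyl ketone, so that step 20 cannot generate an alkoxide next to the antiperiplanar C5–C10 and C1–Br bonds (Grob-type fragmentation).

Step 16
Reactants: 22 methacrolein; 23 triethyl phosphonoacetate
Product: 25 ethyl (2E)-4-methylpenta-2,4-dienoate, via sodium phosphonoacetate salt 24 (not isolated)
Conditions: NaH, THF, 0 °C; then 22, 0 → 23 °C
Reagents that add atoms: none
Why: Horner–Wadsworth–Emmons olefination, in which the stabilised phosphonate anion adds to the aldehyde of 22 in 1,2 fashion and eliminates to the (E)-configured unsaturated ester.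

Step 17
Reactants: 25 ethyl (2E)-4-methylpenta-2,4-dienoate
Product: 26 (2E)-4-methylpenta-2,4-dien-1-ol
Conditions: i-Bu2AlH, CH2Cl2, −78 °C; aq. potassium sodium tartrate
Reagents that add atoms: none
Why: DIBAL reduction of an α,β-unsaturated ester, which at −78 °C in a non-coordinating solvent should proceed by two 1,2-hydride transfers to the allylic alcohol and leave the diene intact.

Step 18
Reactants: 26 (2E)-4-methylpenta-2,4-dien-1-ol
Product: 27 (3E)-5-bromo-2-methylpenta-1,3-diene
Conditions: PBr3, Et2O, 0 °C
Reagents that add atoms: phosphorus tribromide, BrP(Br)Br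
Why: Bromination of a primary allylic alcohol with PBr3 (SN2 on the phosphite ester), which should give the primary dienyl bromide, the conjugated and thermodynamically preferred allylic isomer, with the (E) double bond retained.

Step 19
Reactants: 27 (3E)-5-bromo-2-methylpenta-1,3-diene
Product: 28 diethyl [(2E)-4-methylpenta-2,4-dien-1-yl]phosphonate
Conditions: P(OEt)3, 110 °C
Reagents that add atoms: triethyl phosphite, CCOP(OCC)OCC
Why: Michaelis–Arbuzov reaction, in which the phosphite attacks the primary allylic bromide and the phosphonium intermediate loses bromoethane to give the dienyl phosphonate with the (E) alkene unchanged.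

Step 20
Reactants: 21 C5 trimethylsilyl ether of the methyl ketone; 28 diethyl [(2E)-4-methylpenta-2,4-dien-1-yl]phosphonate
Product: 31 target (1R,5R,7R,10R), via lithiated dienyl phosphonate 29 (not isolated), via trimethylsilyl ether of the target 30 (not isolated)
Conditions: n-BuLi, THF, −78 °C; then 21, −78 → 23 °C; aq. NH4Cl; then citric acid, MeOH, 23 °C
Reagents that add atoms: none
Why: Horner–Wadsworth–Emmons olefination of the methyl ketone with the allylic phosphonate carbanion followed by acid methanolysis of the silyl ether, in which the carbanion should add through its α-carbon and the elimination should place the dienyl chain trans to the bulkier C7 ring carbon, giving the (E) trisubstituted C11=C12 bond while the (E) C13=C14 bond of 28 is carried over.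

Compound list
1 | 2-methylcyclopentane-1,3-dione | CC1C(=O)CCC1=O | starting material
2 | allyl acetate | C=CCOC(C)=O | starting material
3 | 2-methyl-2-(prop-2-en-1-yl)cyclopentane-1,3-dione | C=CCC1(C)C(=O)CCC1=O | intermediate
4 | (2S,3S)-3-hydroxy-2-methyl-2-(prop-2-en-1-yl)cyclopentan-1-one, hydroxyl cis to the allyl group | C=CC[C@@]1(C)[C@@H](O)CCC1=O | intermediate
5 | trifluoromethanesulfonate of 4, configuration unchanged | C=CC[C@@]1(C)[C@@H](OS(=O)(=O)C(F)(F)F)CCC1=O | intermediate (not isolated)
6 | (2R,3R)-3-bromo-2-methyl-2-(prop-2-en-1-yl)cyclopentan-1-one, bromine cis to the methyl group | C=CC[C@@]1(C)[C@H](Br)CCC1=O | intermediate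
7 | 1,3-dithiane | C1CSCSC1 | starting material
8 | 2-lithio-1,3-dithiane | [Li]C1SCCCS1 | intermediate (not isolated)
9 | 3-bromo-1-(1,3-dithian-2-yl)-2-methyl-2-(prop-2-en-1-yl)cyclopentan-1-ol, hydroxyl, methyl and bromine on one face, dithianyl and allyl on the other | C=CC[C@@]1(C)[C@H](Br)CC[C@@]1(O)C2SCCCS2 | intermediate
10 | 3-bromo-1-hydroxy-2-methyl-2-(prop-2-en-1-yl)cyclopentane-1-carbaldehyde, same configuration as 9 | C=CC[C@@]1(C)[C@H](Br)CC[C@@]1(O)C=O | intermediate
11 | 3-methylbut-3-en-2-one | CC(=O)C(C)=C | starting material
12 | 2-methyl-2-(prop-1-en-2-yl)-1,3-dioxolane | CC(=C)C1(C)OCCO1 | intermediate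
13 | 2-(3-chloroprop-1-en-2-yl)-2-methyl-1,3-dioxolane | ClCC(=C)C1(C)OCCO1 | intermediate
14 | 1-[3-bromo-1-hydroxy-2-methyl-2-(prop-2-en-1-yl)cyclopentyl]-3-(2-methyl-1,3-dioxolan-2-yl)but-3-en-1-ol, C5 carbinol as both epimers | C=CC[C@@]1(C)[C@H](Br)CC[C@@]1(O)C(O)CC(=C)C2(C)OCCO2 | intermediate
15 | cis-fused hydroazulene diol: C4 β-hydroxyl, C5 hydroxyl (both epimers), C1 β-bromide, C10 β-methyl, C7=C8, 2-methyl-1,3-dioxolan-2-yl on C7 | CC1(OCCO1)C2=CC[C@@]3(C)[C@H](Br)CC[C@@]3(O)C(O)C2 | intermediate
16 | (1R,4S,10R) cis-fused hydroazulene α-ketol: C4 β-hydroxyl, C5 ketone, C1 β-bromide, C10 β-methyl, C7=C8, dioxolane on C7 | CC1(OCCO1)C2=CC[C@@]3(C)[C@H](Br)CC[C@@]3(O)C(=O)C2 | intermediate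
17 | (1R,5S,10R) trans-decalin α-ketol: C5 α-hydroxyl, C4 ketone, C1 β-bromide, C10 β-methyl, C7=C8, dioxolane on C7 | CC1(OCCO1)C2=CC[C@@]3(C)[C@H](Br)CCC(=O)[C@]3(O)C2 | intermediate
18 | saturated trans-decalin α-ketol, dioxolane-bearing substituent β (equatorial) at C7 | CC1(OCCO1)[C@@H]2CC[C@@]3(C)[C@H](Br)CCC(=O)[C@]3(O)C2 | intermediate
19 | C4 exocyclic methylene analogue of 18 | CC1(OCCO1)[C@@H]2CC[C@@]3(C)[C@H](Br)CCC(=C)[C@]3(O)C2 | intermediate
20 | 7β-acetyl-1β-bromo-10β-methyl-4-methylene-trans-decalin-5α-ol | CC(=O)[C@@H]1CC[C@@]2(C)[C@H](Br)CCC(=C)[C@]2(O)C1 | intermediate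
21 | C5 trimethylsilyl ether of 20 | CC(=O)[C@@H]1CC[C@@]2(C)[C@H](Br)CCC(=C)[C@]2(O[Si](C)(C)C)C1 | intermediate
22 | methacrolein | C=C(C)C=O | starting material
23 | triethyl phosphonoacetate | CCOC(=O)CP(=O)(OCC)OCC | starting material
24 | sodium salt of triethyl phosphonoacetate | CCOC(=O)[CH-]P(=O)(OCC)OCC.[Na+] | intermediate (not isolated)
25 | ethyl (2E)-4-methylpenta-2,4-dienoate | C=C(C)/C=C/C(=O)OCC | intermediate
26 | (2E)-4-methylpenta-2,4-dien-1-ol | C=C(C)/C=C/CO | intermediate
27 | (3E)-5-bromo-2-methylpenta-1,3-diene | C=C(C)/C=C/CBr | intermediate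
28 | diethyl [(2E)-4-methylpenta-2,4-dien-1-yl]phosphonate | C=C(C)/C=C/CP(=O)(OCC)OCC | intermediate
29 | lithiated 28 (carbanion at the carbon next to phosphorus) | C=C(C)/C=C/C([Li])P(=O)(OCC)OCC | intermediate (not isolated)
30 | C5 trimethylsilyl ether of the target | C=C(C)/C=C/C=C(\C)[C@@H]1CC[C@@]2(C)[C@H](Br)CCC(=C)[C@]2(O[Si](C)(C)C)C1 | intermediate (not isolated)
31 | (1R,5R,7R,10R)-1β-bromo-10β-methyl-4-methylene-7β-[(2E,4E)-6-methylhepta-2,4,6-trien-2-yl]-trans-decalin-5α-ol | C=C(C)/C=C/C=C(\C)[C@@H]1CC[C@@]2(C)[C@H](Br)CCC(=C)[C@]2(O)C1 | target

Total step count: 20.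
Longest linear sequence: 14 steps (steps 1–5, 8–15 and 20, from 1).

Steps most likely to fail

1. Step 11. The shift may leak through the syn rotamer, in which the hydroxyl is hydrogen-bonded to the carbonyl or both oxygens are bridged by a cation, so that C10 is delivered to the other face of C5 and the cis-decalin forms. Methoxide may also remove a C6 proton and draw the C7=C8 bond into conjugation before the shift takes place. Fallback, from 16 back to 17: the C4 hydroxyl is capped with N-(trimethylsilyl)imidazole to give the trimethylsilyl ether of the hydroazulene ketol F1. F1 is treated with the bulky monodentate Lewis acid MeAl(O-2,6-t-Bu2-4-MeC6H2)2 in toluene at −78 °C; this binds only the C5 carbonyl oxygen, so no base, hydrogen bond or chelate is present. The Lewis-acid-promoted acyloin shift of the α-siloxy ketone, with transfer of silicon to the new oxygen, should give the C5 trimethylsilyl ether of the decalin ketol F2. Citric acid in methanol then returns the route to 17.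

2. Step 4. The dithianyl anion may attack C4 from the methyl face, or only enolise the hindered ketone. The C4 epimer cannot be used, because the ring of its trans-fused ketol should allow C10 to reach only the carbonyl face that gives the cis-decalin. Fallback, from 4 back to 10, which delivers C5 from the C1 oxygen and postpones the bromination:
   - The hydroxyl of 4, which lies on the allyl face, is silylated with (bromomethyl)chlorodimethylsilane and imidazole to the (bromomethyl)dimethylsilyl ether F3.
   - SmI2 in THF should close the silicon-tethered Barbier adduct, the bicyclic siloxane F4, in which the new C4–C5 bond is necessarily on the face of the C1 oxygen and hence cis to the allyl arm.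
   - Tamao oxidation (H2O2, KF, KHCO3, THF/MeOH) gives the triol F5.
   - 2,2-Dimethoxypropane and PPTS mask the C4/C5 diol as the acetonide F6.
   - The triflate and bromide sequence of step 3 gives the bromo acetonide F7.
   - Aqueous acetic acid frees the bromo diol F8.
   - Oxidation of the primary alcohol with TEMPO and PhI(OAc)2 returns the route to 10.

3. Step 20. Addition of the allylic phosphonate carbanion to the methyl ketone may be slowed by enolisation, and the elimination may give incomplete (E) selectivity at C11=C12. Fallback, from 21 back to 30, which builds the chain in two olefinations of known high (E) preference: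
   - 21 is condensed with 23 and NaH in THF at 60 °C to the (E)-enoate F9.
   - i-Bu2AlH at −78 °C reduces it to the allylic alcohol F10.
   - MnO2 gives the (E)-enal F11.
   - The anion of diethyl (2-methylprop-2-en-1-yl)phosphonate, made with LiN(SiMe3)2, converts the aldehyde into 30, which is desilylated as in step 20.

Further compounds
F1 | step 11 | C4 trimethylsilyl ether of the hydroazulene ketol 16 | CC1(OCCO1)C2=CC[C@@]3(C)[C@H](Br)CC[C@@]3(O[Si](C)(C)C)C(=O)C2
F2 | step 11 | C5 trimethylsilyl ether of the decalin ketol 17 | CC1(OCCO1)C2=CC[C@@]3(C)[C@H](Br)CCC(=O)[C@]3(O[Si](C)(C)C)C2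
F3 | step 4 | (bromomethyl)dimethylsilyl ether of 4 | C=CC[C@@]1(C)[C@@H](O[Si](C)(C)CBr)CCC1=O
F4 | step 4 | bicyclic siloxane with C5 delivered to C4 from the C1 oxygen | C=CC[C@@]1(C)[C@@H]2CC[C@@]1(O)C[Si](C)(C)O2
F5 | step 4 | triol: C1 hydroxyl, C4 hydroxyl, C5 hydroxymethyl | C=CC[C@@]1(C)[C@@H](O)CC[C@@]1(O)CO
F6 | step 4 | acetonide of the C4/C5 diol, C1 hydroxyl free | C=CC[C@@]1(C)[C@@H](O)CC[C@@]1(OC(C)(C)O2)C2
F7 | step 4 | bromo acetonide, C1 bromide cis to the methyl group | C=CC[C@@]1(C)[C@H](Br)CC[C@@]1(OC(C)(C)O2)C2
F8 | step 4 | bromo diol: 3-bromo-1-(hydroxymethyl)-2-methyl-2-(prop-2-en-1-yl)cyclopentan-1-ol | C=CC[C@@]1(C)[C@H](Br)CC[C@@]1(O)CO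
F9 | step 20 | ethyl (E)-3-substituted but-2-enoate from 21, C5 silyl ether kept | CCOC(=O)/C=C(\C)[C@@H]1CC[C@@]2(C)[C@H](Br)CCC(=C)[C@]2(O[Si](C)(C)C)C1
F10 | step 20 | (E)-allylic alcohol from F9 | OC/C=C(\C)[C@@H]1CC[C@@]2(C)[C@H](Br)CCC(=C)[C@]2(O[Si](C)(C)C)C1
F11 | step 20 | (E)-enal from F10 | O=C/C=C(\C)[C@@H]1CC[C@@]2(C)[C@H](Br)CCC(=C)[C@]2(O[Si](C)(C)C)C1
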